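Readings and results were computed on assumed constants; scatter was added.

Theta's books cannot close on the columns you have: at 50.0 min the run shows 22% starting material and 20% target, so 58.0% of the charge stands in neither column.

common to all: starting material 0.50 M

| flask | first nucleophile | second nucleophile | remark | time |
|---|---|---|---|---|
| theta | 0.45 M | 0.475 M | run made earlier |  |
| eta | 0.45 M | 0.66 M | run made earlier |  |
| beta | 0.45 M | 1 M | run made earlier |  |
| east | 0.450 M (fed, over 64.0 min) | 0.475 M | all but first nucleophile at the start; first nucleophile goes in evenly over 64.0 min, the run ends at 80 min | 80 min |
| south-west | 0.450 M | 0.475 M | a single well-mixed tank run continuously and read at steady state, 240 min in it on average |  |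
| south | 0.450 M | 0.475 M | one stirred flow tank at steady state, fed with the mixture as stated, mean residence time 80 min |  |
| north-east | 0.450 M | 0.475 M | a closed flask charged with all of it at once and left for 80 min | 80 min |

| run | time / min | target / % | starting material / % |
|---|---|---|---|
| theta | 10.0 | 8 | 48 |
| theta | 20.0 | 12 | 34 |
| theta | 30.0 | 14 | 28 |
| theta | 40.0 | 20 | 27 |
| theta | 50.0 | 20 | 22 |
| eta | 4.00 | 4 | 69 |
| eta | 12.0 | 12 | 42 |
| eta | 20.0 | 11 | 28 |
| eta | 30.0 | 14 | 29 |
| eta | 50.0 | 20 | 21 |
| beta | 4.00 | 3 | 70 |
| beta | 8.00 | 9 | 51 |
| beta | 15.0 | 8 | 34 |
| beta | 25.0 | 17 | 30 |
| beta | 50.0 | 21 | 20 |

(readings scatter by 2 percentage points)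

- the set-up with the highest amount of target at the outlet or at the end, in percent of the starting material put in ("none" if the first two lie within 2 percentage points) (east / south-west / south / north-east / none)
- amount of target at the outlet or at the end, in percent of the starting material put in, east
- amount of target at the outlet or at the end, in percent of the starting material put in, south-west
- amount of target at the outlet or at the end, in percent of the starting material put in, south
- amount of target at the outlet or at the end, in percent of the starting material put in, north-east

- the stated concentrations are those of everything mixed, before any reaction; amounts are the same in each set-up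
- the feed brings no volume worth counting
- the earlier runs were made in a closed, stirred flask

Go through the ledger entry by entry. At 50.0 min eta and beta, with 0.66 M and 1 M of second nucleophile, read 20% and 21% target, against theta's 20% and a scatter of 2 percentage points, so these runs show no clear charge on target from second nucleophile. First nucleophile was charged at 90.0% of the starting material. Book one of it per target, and theta still holds 0.350 M free.

The entry to follow is the late one: from 20.0 min to 50.0 min theta gains 8 points of target. Target gained per minute as a fraction of the charge, divided by the mean starting material, also as a fraction of the charge, and by the mean free first nucleophile in molar over that stretch, is the late target constant, 1.54 M⁻¹ h⁻¹. It is a reading and carries the scatter of its end points. My own reckoning holds theta's last values steady up to 80 min in north-east, which has the same charge in a closed flask, and gives 25.9%.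

The forecast names south-west as best, with 16% for east, 29% for south-west, 21% for south and 24% for north-east, which is lower than my figure. It says: “The long tank probably wins, but this is uncertain.”

The flask gives south-west as best, with east 15.6%, south-west 32.0%, south 21.4% and north-east 26.7%, so the forecast stands within tolerance.

    second nucleophile + intermediate → other capture product (k = 13.0 M⁻¹ h⁻¹)
    starting material ⇌ intermediate (K = 0.0470, k = 14.0 h⁻¹)
    first nucleophile + intermediate → target (k = 39.0 M⁻¹ h⁻¹)
    intermediate → side product (k = 4.90 h⁻¹)
    starting material ⇌ dormant form (K = 1.50, k = 4.50 h⁻¹)
    2 starting material → self-condensation product (k = 0.00110 M⁻¹ h⁻¹)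

In north-east, at charged concentrations, the half-life of intermediate by the making of target alone is 2.4 min, shorter than the 6.7 min by its loss to other capture product alone. The constant 1.54 M⁻¹ h⁻¹, applied to north-east's state at 40.0 min and held for the second half of the time, gives 9.4 points more target, and the flask gains 8.5 points. In the neighbour of east charged with 0.11 M first nucleophile, the end state of 27% starting material and 81% of its own first nucleophile, held over 80 min, gives 4.94%. The computed target there is 4.25%.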